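All runs stem from a simulated flask for an exercise; scatter was added.

One rate constant cannot draw the dawn run: starting material falls at 0.290 /min over the first 0.500 min, but at 0.142 /min over the whole 8.00 min, which is less. So I give up the curve and keep its mean, k: the natural log of charged over remaining starting material, divided by the time. Midway this errs, since dawn's k puts 56.7% at 4.00 min, where the reading is 40.2%. At the end time it matches by construction, and that is the time I need.

| setting | dawn | midnight | autumn | flask |
|---|---|---|---|---|
| starting material | 0.50 M | 0.50 M | 1 M | 0.50 M |
| reagent | 0.44 M | 0.98 M | 0.65 M | 0.650 M |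
| initiator | 4.9 mM | 4.9 mM | 4.9 mM | 4.9 mM |
| remark | run made earlier | run made earlier | run made earlier |  |
| time |  |  |  | 8.0 min |

| run | time / min | starting material / % | target / % |
|---|---|---|---|
| dawn | 0.500 | 86.5 | 16.9 |
| dawn | 1.50 | 64.0 | 33.1 |
| dawn | 3.00 | 47.6 | 43.5 |
| dawn | 4.00 | 40.2 | 45.4 |
| dawn | 6.00 | 35.0 | 45.3 |
| dawn | 8.00 | 32.2 | 42.0 |
| midnight | 0.667 | 78.4 | 19.9 |
| midnight | 1.00 | 69.6 | 29.1 |
| midnight | 2.00 | 53.7 | 43.0 |
| midnight | 3.00 | 42.4 | 48.0 |
| midnight | 5.00 | 32.5 | 50.9 |
| midnight | 8.00 | 25.2 | 49.7 |
| autumn | 0.667 | 79.4 | 18.4 |
| autumn | 2.00 | 61.5 | 34.1 |
| autumn | 4.00 | 51.0 | 37.2 |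
| autumn | 6.00 | 47.7 | 35.0 |
| autumn | 8.00 | 50.3 | 33.0 |

(standard deviation of a reading: 1 percentage point)

* why nothing more happens at 8.0 min, or that something still does (the reagent has run out first / forward and back rates have come level / all of the starting material has reacted / it is still moving)
* part of the starting material gone at 8.0 min
* the target standing at 8.0 min, as a percentage of the starting material charged

- percent here means starting material units held: one ended chains B counts as two
- reactions considered so far: initiator -> 2 initiating radical; starting material + initiating radical -> chain carrier; reagent + chain carrier -> target + initiating radical; 2 initiating radical -> ended chains A; 2 chain carrier -> ended chains B; 2 reagent -> homo dimer; target <-> isomer of the product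
- the reaction counts as stopped when no species that holds the starting material changes by six tenths of a point or more over the second half of the time

Now the settings. By hand, more reagent should speed the chain. From dawn to midnight it rises to twice its charge, and k goes from 0.142 /min to 0.172 /min. By hand, more starting material against the same reagent should leave a larger share. Autumn, with twice the flask's starting material and the flask's reagent, reads a k of 0.0859 /min, lower than dawn's and midnight's, though it differs from each of them in both charges.

Going straight from dawn to midnight at the flask's reagent, I take the flask's mean k, a plain average over the time, as 0.154 /min. That means 70.7% gone. The same step gives target 45.0%. Dawn still lost 8 percentage points after 4.00 min, so I expect movement.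

The forecast says it is still moving, with 71% gone and 46% target, noting that “The flask has more reagent than dawn”.

The flask gives it is still moving, with 73.0% gone and 46.7% target.

    initiator → 2 initiating radical (k = 0.00870 /s)
    starting material + initiating radical → chain carrier (k = 1400 /M/s)
    reagent + chain carrier → target + initiating radical (k = 7800 /M/s)
    2 initiating radical → ended chains A (k = 1.70 × 10⁶ /M/s)
    2 chain carrier → ended chains B (k = 8.00 × 10⁶ /M/s)
    2 reagent → homo dimer (k = 0.00310 /M/s)
    target ⇌ isomer of the product (K = 1.20, k = 0.00170 /s)

Of its charge, the flask keeps 1.5% of initiator, less than the 27% of starting material. Its own mean k is 0.164 /min, against my 0.154 /min. Now take a flask like this one with 0.020 M of initiator. Scaling my k by the root of the initiator charge, a guess from radicals ending in pairs, gives 0.310 /min, and so 8.36% of the starting material left. That flask holds 6.4%.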